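**Plan**

Eudesmane numbering is used: ring A = C1–C5/C10, ring B = C5–C10; C4 carries the exocyclic CH2 (C15), C10 the methyl, C6 the ester oxygen, C7 the isopropyl group.
Cuts: (a) the C6–O acyl bond (esterification with acetyl-protected p-coumaric acid); (b) C4=C15 (methylenation of a C4 ketone); (c) C9–C10 and C5–C6 together, by one Diels–Alder reaction.
Enabling feature: ring B is a six-membered carbocycle whose C6–C7–C8–C9 arc carries oxygen at one end (a 1-oxy diene, C7=C8 as retron), and whose C5–C10 bond lies next to C4, a latent carbonyl. Ring A at the C4-ketone level is therefore 3-methylcyclohex-2-enone, a dienophile of matching polarity (C9 to the β-carbon C10, C6 to the α-carbon C5).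
Forward: the C6–C9 diene is made from 3-methylbutanal and acetaldehyde; ring B is closed onto intact ring A in one enantioselective endo [4+2]; the helpers are then removed (silyl group off O6, C7=C8 hydrogenated, C4=O turned into C4=CH2); the ester is attached last.
Stereochemistry: C10 (absolute) from a chiral boron Lewis acid; C6 from endo addition of the (1E)-diene; C7 from hydroxyl-directed hydrogenation (H syn to O6); C5, set cis in the cycloaddition, is inverted to the trans ring fusion by enolate equilibration through the C4 ketone.

Key step: step 4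

Assumption: the (S)-configured oxazaborolidinium salt is taken to expose the face of 8 that is Si at C2 and C3 (enone locants); should the sense of induction be the opposite one, the (R)-catalyst is used and nothing else changes.

**Route**

Step 1
Reactants: 1 3-methylbutanal
Product: 2 N-cyclohexyl-3-methylbutan-1-imine
Conditions: cyclohexylamine (1.0 equiv), 4 Å molecular sieves, Et2O, 0 °C → rt; distillation
Reagents that add atoms: cyclohexylamine, NC1CCCCC1
Why: Condensation of the aldehyde with a primary amine gives the aldimine, which suppresses self-aldol reaction and allows regiospecific α-metalation in the next step (directed aldol strategy).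

Step 2
Reactants: 2 N-cyclohexyl-3-methylbutan-1-imine; 3 acetaldehyde
Product: 6 (2E)-2-(propan-2-yl)but-2-enal, via lithium aza-enolate 4 (not isolated), via lithium aldolate imine 5 (not isolated)
Conditions: LiN(iPr)2 (1.05 equiv), THF, −78 → 0 °C; 3, −78 °C; then aqueous oxalic acid, reflux (steam distillation)
Reagents that add atoms: water, O
Why: Wittig directed aldol condensation: the metalated aldimine adds to acetaldehyde, and acidic hydrolysis with dehydration should give the conjugated enal as its thermodynamically preferred (E) isomer.

Step 3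
Reactants: 6 (2E)-2-(propan-2-yl)but-2-enal
Product: 7 tert-butyl(dimethyl){[(1E)-2-(propan-2-yl)buta-1,3-dien-1-yl]oxy}silane
Conditions: tBuMe2SiOTf (1.2 equiv), Et3N (1.5 equiv), Et2O, 0 °C → rt; distillation
Reagents that add atoms: tert-butyldimethylsilyl trifluoromethanesulfonate, CC(C)(C)[Si](C)(C)OS(=O)(=O)C(F)(F)F
Why: Vinylogous soft enolization (O-silylation, then γ-deprotonation of the methyl group by Et3N) gives the 1-silyloxy diene, and deprotonation from the favoured s-trans enal conformer places oxygen anti to the vinyl group, which is the (1E) geometry needed for the cycloaddition.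

Step 4
Reactants: 7 tert-butyl(dimethyl){[(1E)-2-(propan-2-yl)buta-1,3-dien-1-yl]oxy}silane; 8 3-methylcyclohex-2-en-1-one
Product: 9 (4aR,8R,8aR)-8-{[tert-butyl(dimethyl)silyl]oxy}-4a-methyl-7-(propan-2-yl)-3,4,4a,5,8,8a-hexahydronaphthalen-1(2H)-one (cis-fused; eudesmane positions 5β-H/6α-OSi/10β-CH3; C7=C8)
Conditions: (S)-1-(2-methylphenyl)-3,3-diphenyltetrahydro-1H,3H-pyrrolo[1,2-c][1,3,2]oxazaborole (C24H24BNO, 20 mol %), HN(SO2CF3)2 (16 mol %), slight excess of the diene, CH2Cl2, −78 → −20 °C; Et3N quench
Reagents that add atoms: none
Why: Proposed new method: the protonated oxazaborolidine should bind the C4 carbonyl of 8 on the lone pair syn to C5–H, lower the enone LUMO and block one face, so that 7 adds in a concerted but asynchronous endo [4+2] in which the unsubstituted terminus C9 (largest HOMO coefficient) bonds first to the β-carbon C10 and the oxygenated terminus C6 then closes onto the α-carbon C5. The closest known reaction types are the oxazaborolidinium-catalysed enantioselective Diels–Alder reaction of cyclohex-2-enone and quinones with silyloxy dienes and the AlCl3-catalysed racemic Diels–Alder reaction of 3-methylcyclohex-2-enone itself; new is the β-methyl enone, which forms a quaternary centre, in the enantioselective manifold. Ring B is closed as a six-membered ring by suprafacial [4+2] cycloaddition onto the C5=C10 bond of intact ring A, which fixes H-5 and the C10 methyl cis. C10, and with it the absolute configuration, is set by the catalyst-controlled attack on the face that is Si at both alkene carbons; C5 follows from the suprafacial addition; C6 follows from the (1E) diene geometry combined with the endo orientation of the C4 carbonyl, which puts O6 anti to the angular methyl. The step needs regioselectivity (C6 to C5, not to C10), endo selectivity and enantioface selectivity: the first is secured by the 1-silyloxy group overriding the 2-alkyl group, the second by the Lewis-acid-enhanced preference for the carbonyl under the diene, the third by the catalyst.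

Step 5
Reactants: 9 cis-fused silyl ether
Product: 10 (4aR,8R,8aR)-8-hydroxy-4a-methyl-7-(propan-2-yl)-3,4,4a,5,8,8a-hexahydronaphthalen-1(2H)-one
Conditions: HF·pyridine, pyridine, THF, 0 °C → rt
Reagents that add atoms: none
Why: Fluoride-mediated Si–O cleavage under buffered, weakly acidic conditions should free the C6 hydroxyl without enolizing the β-oxy ketone, so that C5 and C6 are untouched and β-elimination is avoided.

Step 6
Reactants: 10 cis-fused hydroxy enone
Product: 11 (4aR,7S,8S,8aR)-8-hydroxy-4a-methyl-7-(propan-2-yl)octahydronaphthalen-1(2H)-one (cis-fused; 5β-H/6α-OH/7β-isopropyl/10β-CH3)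
Conditions: H2 (1 atm), [Ir(cod)(PCy3)(py)]PF6 (5 mol %), CH2Cl2, 0 °C → rt
Reagents that add atoms: none
Why: Hydroxyl-directed homogeneous hydrogenation: the cationic iridium centre binds the allylic C6 hydroxyl and delivers H2 to the same (α) face of the trisubstituted C7=C8 bond, so H-7 ends syn to O6 and the isopropyl group β.

Step 7
Reactants: 11 cis-fused hydroxy ketone
Product: 12 (4aR,7S,8S,8aS)-8-hydroxy-4a-methyl-7-(propan-2-yl)octahydronaphthalen-1(2H)-one (trans-fused; 5α-H)
Conditions: NaOMe (0.2 equiv), MeOH, 25 °C; residual 11 separated and resubmitted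
Reagents that add atoms: none
Why: Thermodynamic epimerization at C5 through the C4 enolate: with ring B held as a chair by the equatorial isopropyl and hydroxyl groups, the cis isomer is confined to the conformer with C4 axial on ring B (the situation of A/B-cis 4-oxo steroids, which equilibrate to the A/B-trans ketones), so the trans-fused ketone should predominate; loss of O6 is not expected because the equatorial C6–O bond lies in the nodal plane of the enolate, and retro-aldol cleavage is disfavoured because the C5–C6 bond lies in the plane of the C4 carbonyl.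

Step 8
Reactants: 12 trans-fused hydroxy ketone
Product: 13 (1S,2S,4aR,8aS)-4a-methyl-8-methylidene-2-(propan-2-yl)decahydronaphthalen-1-ol (eudesm-4(15)-en-6α-ol)
Conditions: Ph3PCH3Br (4 equiv), KOtBu (3.8 equiv), toluene, 80 °C
Reagents that add atoms: methylenetriphenylphosphorane (formed from methyltriphenylphosphonium bromide and KOtBu), C=P(c1ccccc1)(c1ccccc1)c1ccccc1
Why: Wittig methylenation with excess ylide in hot toluene is the standard way to turn hindered angular-methyl 4-oxo decalins into 4(15)-enes; O6 is present as an alkoxide that cannot leave by β-elimination, and the basic medium only maintains the trans-favouring C5 equilibrium of step 7.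

Step 9
Reactants: 13 eudesm-4(15)-en-6α-ol; 14 (2E)-3-[4-(acetyloxy)phenyl]prop-2-enoic acid
Product: 15 (1S,2S,4aR,8aS)-4a-methyl-8-methylidene-2-(propan-2-yl)decahydronaphthalen-1-yl (2E)-3-[4-(acetyloxy)phenyl]prop-2-enoate
Conditions: DCC (1.5 equiv), DMAP (0.3 equiv), CH2Cl2, 0 °C → rt
Reagents that add atoms: none
Why: Steglich esterification (carbodiimide activation, acyl transfer through the acylpyridinium ion) acylates the hindered equatorial C6 alcohol with retention at C6, the phenol being masked as acetate so that it cannot compete as a nucleophile.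

Step 10
Reactants: 15 acetate-protected ester
Product: 16 (1S,2S,4aR,8aS)-4a-methyl-8-methylidene-2-(propan-2-yl)decahydronaphthalen-1-yl (2E)-3-(4-hydroxyphenyl)prop-2-enoate (CNP0321375.1)
Conditions: K2CO3 (0.2 equiv), MeOH, 0 °C
Reagents that add atoms: none
Why: Chemoselective methanolysis of the aryl acetate: phenoxide is a far better leaving group than the hindered secondary alkoxide and the emerging phenolate deactivates the cinnamate carbonyl, so the C6 ester and the (E)-alkene should remain intact.

**Compound list**

1 | 3-methylbutanal | CC(C)CC=O | starting material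
2 | N-cyclohexyl-3-methylbutan-1-imine | CC(C)CC=NC1CCCCC1 | intermediate
3 | acetaldehyde | CC=O | starting material
4 | lithium cyclohexyl(3-methylbut-1-en-1-yl)azanide (aza-enolate of 2) | [Li+].CC(C)C=C[N-]C1CCCCC1 | intermediate (not isolated)
5 | lithium 3-[(cyclohexylimino)methyl]-4-methylpentan-2-olate (mixture of diastereomers) | [Li+].CC([O-])C(C=NC1CCCCC1)C(C)C | intermediate (not isolated)
6 | (2E)-2-(propan-2-yl)but-2-enal | C/C=C(\C(C)C)C=O | intermediate
7 | tert-butyl(dimethyl){[(1E)-2-(propan-2-yl)buta-1,3-dien-1-yl]oxy}silane | CC(C)/C(C=C)=C\O[Si](C)(C)C(C)(C)C | intermediate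
8 | 3-methylcyclohex-2-en-1-one | CC1=CC(=O)CCC1 | starting material
9 | (4aR,8R,8aR)-8-{[tert-butyl(dimethyl)silyl]oxy}-4a-methyl-7-(propan-2-yl)-3,4,4a,5,8,8a-hexahydronaphthalen-1(2H)-one | O=C1CCC[C@]2(C)CC=C(C(C)C)[C@H](O[Si](C)(C)C(C)(C)C)[C@H]12 | intermediate
10 | (4aR,8R,8aR)-8-hydroxy-4a-methyl-7-(propan-2-yl)-3,4,4a,5,8,8a-hexahydronaphthalen-1(2H)-one | O=C1CCC[C@]2(C)CC=C(C(C)C)[C@H](O)[C@H]12 | intermediate
11 | (4aR,7S,8S,8aR)-8-hydroxy-4a-methyl-7-(propan-2-yl)octahydronaphthalen-1(2H)-one (cis-fused) | O=C1CCC[C@]2(C)CC[C@@H](C(C)C)[C@H](O)[C@H]12 | intermediate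
12 | (4aR,7S,8S,8aS)-8-hydroxy-4a-methyl-7-(propan-2-yl)octahydronaphthalen-1(2H)-one (trans-fused) | O=C1CCC[C@]2(C)CC[C@@H](C(C)C)[C@H](O)[C@@H]12 | intermediate
13 | (1S,2S,4aR,8aS)-4a-methyl-8-methylidene-2-(propan-2-yl)decahydronaphthalen-1-ol | C=C1CCC[C@]2(C)CC[C@@H](C(C)C)[C@H](O)[C@@H]12 | intermediate
14 | (2E)-3-[4-(acetyloxy)phenyl]prop-2-enoic acid | CC(=O)Oc1ccc(/C=C/C(=O)O)cc1 | starting material
15 | (1S,2S,4aR,8aS)-4a-methyl-8-methylidene-2-(propan-2-yl)decahydronaphthalen-1-yl (2E)-3-[4-(acetyloxy)phenyl]prop-2-enoate | C=C1CCC[C@]2(C)CC[C@@H](C(C)C)[C@H](OC(=O)/C=C/c3ccc(OC(C)=O)cc3)[C@@H]12 | intermediate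
16 | (1S,2S,4aR,8aS)-4a-methyl-8-methylidene-2-(propan-2-yl)decahydronaphthalen-1-yl (2E)-3-(4-hydroxyphenyl)prop-2-enoate | C=C1CCC[C@]2(C)CC[C@@H](C(C)C)[C@H](OC(=O)/C=C/c3ccc(O)cc3)[C@@H]12 | target

**Summary**

Total step count: 10. Longest linear sequence: 10 steps (1 → 16); 8 and 14 enter as commercial materials.

**Steps most likely to fail**

Step 4 (bears the label). What may go wrong: insufficient activation of the β,β-disubstituted enone by the boron catalyst, vinylogous Mukaiyama–Michael addition without ring closure, protodesilylation of the diene, or weak enantioface discrimination. Fallback (known chemistry, racemic cycloaddition plus resolution instead of asymmetric catalysis): setting out from 7 and 8, the cycloaddition is run without catalyst at 12–15 kbar in CH2Cl2 at 25 °C, an established way to make β-substituted cyclohexenones add oxygenated dienes with the same ortho/endo preference, to give the racemic cis-fused silyl ether F1. HF·pyridine converts it into the racemic hydroxy enone F2. This is resolved by preparative chromatography on a chiral stationary phase (amylose tris(3,5-dimethylphenylcarbamate), CO2/MeOH), the unwanted (4aS,8S,8aS)-hydroxy enone F3 being set aside. The route is rejoined at 10.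

Step 7. What may go wrong: the C5 equilibrium may not lie far enough on the trans side, or retro-aldol opening of the β-hydroxy ketone may erode C6 and C7. Fallback (kinetic syn addition instead of equilibration; bypasses steps 7 and 8): setting out from 11, acid-catalysed dehydration (p-TsOH, toluene, 80 °C) gives the conjugated enone F4, in which C5 and C6 are trigonal. CeCl3-mediated 1,2-addition of Me3SiCH2Li gives the tertiary β-hydroxysilane F5 (both C4 epimers serve), which masks the future methylene group. Hydroboration and oxidation (BH3·THF; then NaOH, H2O2) of the C5=C6 bond from the α face, anti to the angular methyl and the isopropyl group as in the hydroboration of 5-ene steroids, installs H-5α and the 6α-hydroxyl in one syn addition to give the silyl diol F6. Peterson elimination (KH, THF, rt) then releases the exocyclic methylene, and the route is rejoined at 13.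

Step 6. What may go wrong: sluggish reduction of the hindered trisubstituted C7=C8 bond with catalyst deactivation, or loss of facial control if the C4 carbonyl competes as the directing group. Fallback (radical hydrogen-atom transfer under thermodynamic control instead of directed metal hydrogenation): setting out from 10, treatment with Mn(dpm)3 (cat.), PhSiH3 and tBuOOH in iPrOH at rt transfers a hydrogen atom to C8. The resulting tertiary C7 radical takes up the second hydrogen axially, which leaves the isopropyl group equatorial (β, trans to the C6 hydroxyl). The route is rejoined at 11, and this fallback makes no new compound (entry F0).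

**Further compounds**

F1 | step 4 | racemic (4aR*,8R*,8aR*)-8-{[tert-butyl(dimethyl)silyl]oxy}-4a-methyl-7-(propan-2-yl)-3,4,4a,5,8,8a-hexahydronaphthalen-1(2H)-one | O=C1CCC[C@]2(C)CC=C(C(C)C)[C@H](O[Si](C)(C)C(C)(C)C)[C@H]12.O=C1CCC[C@@]2(C)CC=C(C(C)C)[C@@H](O[Si](C)(C)C(C)(C)C)[C@@H]12
F2 | step 4 | racemic (4aR*,8R*,8aR*)-8-hydroxy-4a-methyl-7-(propan-2-yl)-3,4,4a,5,8,8a-hexahydronaphthalen-1(2H)-one | O=C1CCC[C@]2(C)CC=C(C(C)C)[C@H](O)[C@H]12.O=C1CCC[C@@]2(C)CC=C(C(C)C)[C@@H](O)[C@@H]12
F3 | step 4 | (4aS,8S,8aS)-8-hydroxy-4a-methyl-7-(propan-2-yl)-3,4,4a,5,8,8a-hexahydronaphthalen-1(2H)-one | O=C1CCC[C@@]2(C)CC=C(C(C)C)[C@@H](O)[C@@H]12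
F4 | step 7 | (4aR,7S)-4a-methyl-7-(propan-2-yl)-3,4,4a,5,6,7-hexahydronaphthalen-1(2H)-one | O=C1CCC[C@]2(C)CC[C@@H](C(C)C)C=C12
F5 | step 7 | (4aR,7S)-4a-methyl-7-(propan-2-yl)-1-[(trimethylsilyl)methyl]-1,2,3,4,4a,5,6,7-octahydronaphthalen-1-ol (C1 epimers) | C[Si](C)(C)CC1(O)CCC[C@]2(C)CC[C@@H](C(C)C)C=C12
F6 | step 7 | (4aR,7S,8S,8aS)-4a-methyl-7-(propan-2-yl)-1-[(trimethylsilyl)methyl]decahydronaphthalene-1,8-diol (C1 epimers) | C[Si](C)(C)CC1(O)CCC[C@]2(C)CC[C@@H](C(C)C)[C@H](O)[C@@H]12
F0 | step 6 | none | none
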